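**Plan** (labdane locants C1–C20 are used in the text)
1. Cuts, backwards: C20 aldehyde and C19 acetate from a C20 ester and a C19 nitrile; butenolide cut at C12–C13 (B-alkyl Suzuki–Miyaura coupling); C17 cut from C8 (methylenation of a C8 ketone made from a C8=C9 alkene); ring A cut at C3–C4 and C1–C10 in one operation; last the C4–C5 bond (Michael addition).
2. Feature used: the quaternary carbons C4 and C10 of ring A are 1,3-related through C5–H, each bears a one-carbon group at carboxyl level (C19, C20), and C10 adjoins the C8/C9 sector of ring B. C10 can therefore react as the α-carbon of a C8=C9–C10=C20 dienolate and C4 as a nitrile-stabilised carbanion, and a C1–C3 dielectrophile stitches them into ring A.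
3. Forward: ring B first (cyclohexenone ester), C4 unit onto C5, vinyl onto C9, ring A by a one-flask [3+3] annulation, then C19/C20 adjustment, butenolide, C8 ketone, exocyclic methylene, aldehyde.
4. Stereochemistry: C5 from a catalytic asymmetric Michael addition; C10 by alkylation anti to the C5 side chain (trans ring fusion); C4 in the ring closure (cyano axial, methyl equatorial); C9 by equilibration next to the C8 ketone.

Key step: step 6

Assumption: the quinine-derived catalyst of step 2 is taken to deliver the S configuration at the new ring stereocentre; if the sense is the opposite, its quinidine-derived pseudo-enantiomer is used. In names of bicyclic compounds the naphthalene positions 1, 2, 4a, 5 and 8a are labdane C9, C8, C5, C4 and C10.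

**Step 1**
Reactants: 1 methyl 2-oxocyclohexane-1-carboxylate
Product: 4 methyl 6-oxocyclohex-1-ene-1-carboxylate, via α-phenylselanyl keto ester 2 (not isolated), via selenoxide 3 (not isolated)
Conditions: PhSeCl, pyridine, CH2Cl2, 0 °C; then 30% aq. H2O2, 0 °C → rt
Reagents that add atoms: none
Why: α-Selenenylation of the β-keto ester, oxidation and syn-elimination of the selenoxide (selenoxide elimination) can only take the ring β-hydrogens and should give the enone ester, which is used at once.

**Step 2**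
Reactants: 4 methyl 6-oxocyclohex-1-ene-1-carboxylate; 5 ethyl 2-cyanopropanoate (racemic)
Product: 6 methyl (6S)-6-(2-cyano-1-ethoxy-1-oxopropan-2-yl)-2-oxocyclohexane-1-carboxylate (epimers at C1 and at the quaternary side-chain carbon)
Conditions: quinine-derived tertiary amine–thiourea catalyst [9-amino(9-deoxy)epi-quinine 3,5-bis(trifluoromethyl)phenyl thiourea] (10 mol %), toluene, −20 °C
Reagents that add atoms: none
Why: Michael addition under bifunctional catalysis, in which the amine deprotonates the cyano ester and the thiourea binds the 1,3-dicarbonyl acceptor, should set the ring stereocentre (future C5) by catalyst control; the two other centres are erased later.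

**Step 3**
Reactants: 6 Michael adduct
Product: 7 methyl (6R)-6-(2-cyano-1-ethoxy-1-oxopropan-2-yl)-2-{[(trifluoromethyl)sulfonyl]oxy}cyclohex-1-ene-1-carboxylate
Conditions: Tf2O, iPr2NEt, CH2Cl2, −78 °C
Reagents that add atoms: triflic anhydride, O=S(=O)(OS(=O)(=O)C(F)(F)F)C(F)(F)F
Why: O-Sulfonylation of the enol of the β-keto ester (enol triflate formation) at low temperature, where retro-Michael cleavage should not compete.

**Step 4**
Reactants: 7 enol triflate
Product: 8 methyl (6S)-6-(2-cyano-1-ethoxy-1-oxopropan-2-yl)-2-ethenylcyclohex-1-ene-1-carboxylate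
Conditions: CH2=CHBF3K, PdCl2(dppf) (5 mol %), Et3N, n-PrOH, 80 °C
Reagents that add atoms: potassium vinyltrifluoroborate, C=C[B-](F)(F)F.[K+]
Why: Suzuki–Miyaura coupling of the electron-poor alkenyl triflate; the vinyl group has no γ-hydrogen, so C8–H is later the only vinylogous acidic site.

**Step 5**
Reactants: 8 diene diester
Product: 9 methyl (6R)-6-[(1RS)-1-cyanoethyl]-2-ethenylcyclohex-1-ene-1-carboxylate
Conditions: LiCl, H2O, DMSO, 140 °C
Reagents that add atoms: none
Why: Krapcho dealkoxycarbonylation: chloride dealkylates the activated α-cyano ethyl ester, and loss of CO2 and protonation leave the secondary nitrile (both C4 epimers, since C4 is deprotonated in step 6), while the unactivated conjugated methyl ester should survive.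

**Step 6**
Reactants: 9 dienoate nitrile; 10 1-chloro-3-iodopropane
Product: 12 methyl (4aR,5R,8aS)-5-cyano-1-ethenyl-5-methyl-4,4a,5,6,7,8-hexahydronaphthalene-8a(3H)-carboxylate, via chloropropyl diene ester 11 (not isolated)
Conditions: KN(SiMe3)2 (1.0 equiv), THF, −78 °C; 10, −78 → −20 °C; then KN(SiMe3)2 (1.3 equiv), −78 °C → rt
Reagents that add atoms: none
Why: The first portion of base removes a γ-hydrogen (C8–H) of the vinylogous ester, and the extended dienolate is alkylated at its α-carbon C10 by the iodide end of 10 (deconjugative α-alkylation of a 2-alkenoate dienolate is the closest known type), which moves the ring alkene to C8=C9; the second portion of base forms the nitrile-stabilised carbanion at C4, which displaces chloride (nitrile-anion cyclisation). Ring A closes in the 6-exo-tet mode. C10 is set by allylic 1,3-strain in the dienolate, which holds the C5 side chain pseudo-axial so that the electrophile enters anti to it, leaving C1 and C4 trans on ring B and hence a trans ring fusion. C4 is set in the chair transition state of the ring closure, where the slim linear cyano group takes the axial site syn to the C10 ester and the methyl group the equatorial site, the alternative suffering a methyl/ester 1,3-diaxial clash. The step needs site selectivity (C10 before C4, so that C4 is fixed in the ring closure and not in an open-chain alkylation), secured by the higher acidity of the vinylogous γ-hydrogen with one equivalent of base in the first stage and by iodide reacting before chloride. It also needs α- over γ-alkylation of the dienolate, which is the normal kinetic course for ester dienolates.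

**Step 7**
Reactants: 12 decalin ester nitrile
Product: 13 (4aR,5R,8aS)-1-ethenyl-8a-(hydroxymethyl)-5-methyl-3,4,4a,5,6,7,8,8a-octahydronaphthalene-5-carbonitrile
Conditions: LiBH4, THF, 0 → 40 °C
Reagents that add atoms: none
Why: LiBH4 reduces esters and leaves nitriles and alkenes untouched (chemoselective hydride reduction); the temperature is kept moderate so that the alkoxide does not add to the 1,3-diaxial nitrile.

**Step 8**
Reactants: 13 hydroxy nitrile
Product: 14 (4aR,5R,8aS)-8a-({[tert-butyl(dimethyl)silyl]oxy}methyl)-1-ethenyl-5-methyl-3,4,4a,5,6,7,8,8a-octahydronaphthalene-5-carbonitrile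
Conditions: TBSOTf, 2,6-lutidine, CH2Cl2, 0 °C
Reagents that add atoms: tert-butyldimethylsilyl triflate, CC(C)(C)[Si](C)(C)OS(=O)(=O)C(F)(F)F
Why: Silylation of the hindered neopentyl alcohol with the silyl triflate (silyl ether protection) masks C20–OH through the hydride, palladium and Lewis acid steps.

**Step 9**
Reactants: 14 silyl ether nitrile
Product: 16 (4aS,5R,8aS)-8a-({[tert-butyl(dimethyl)silyl]oxy}methyl)-1-ethenyl-5-methyl-3,4,4a,5,6,7,8,8a-octahydronaphthalene-5-carbaldehyde, via aldimine 15 (not isolated)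
Conditions: iBu2AlH, toluene, −78 → −20 °C; then aq. HCl (pH 3), 0 °C
Reagents that add atoms: water, O
Why: iBu2AlH adds once to the nitrile to give an N-aluminated aldimine that resists further reduction and is hydrolysed to the aldehyde on work-up (nitrile-to-aldehyde reduction).

**Step 10**
Reactants: 16 C19 aldehyde
Product: 17 [(4aR,5R,8aS)-8a-({[tert-butyl(dimethyl)silyl]oxy}methyl)-1-ethenyl-5-methyl-3,4,4a,5,6,7,8,8a-octahydronaphthalen-5-yl]methanol
Conditions: NaBH4, MeOH, 0 °C
Reagents that add atoms: none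
Why: Borohydride reduction of the hindered aldehyde to the primary alcohol.

**Step 11**
Reactants: 17 C19 alcohol
Product: 18 [(4aR,5R,8aS)-8a-({[tert-butyl(dimethyl)silyl]oxy}methyl)-1-ethenyl-5-methyl-3,4,4a,5,6,7,8,8a-octahydronaphthalen-5-yl]methyl acetate
Conditions: Ac2O, pyridine, DMAP (cat.), CH2Cl2, rt
Reagents that add atoms: acetic anhydride, CC(=O)OC(C)=O
Why: DMAP-catalysed acetylation installs the C19 acetate while C20 is still masked, so that no lactol can form between C19–OH and a C20 aldehyde.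

**Step 12**
Reactants: 18 diene acetate; 19 3-bromofuran-2(5H)-one
Product: 21 [(4aR,5R,8aS)-8a-({[tert-butyl(dimethyl)silyl]oxy}methyl)-5-methyl-1-[2-(2-oxo-2,5-dihydrofuran-3-yl)ethyl]-3,4,4a,5,6,7,8,8a-octahydronaphthalen-5-yl]methyl acetate, via B-alkyl-9-BBN borane 20 (not isolated)
Conditions: 9-BBN, THF, 0 °C → rt; then 19, PdCl2(dppf) (5 mol %), AsPh3 (10 mol %), Cs2CO3, DMF/H2O, rt
Reagents that add atoms: none
Why: Anti-Markovnikov hydroboration with bulky 9-BBN should take only the terminal vinyl group of the diene, and B-alkyl Suzuki–Miyaura coupling with the α-bromo enoate joins C12 to C13 and brings in the finished butenolide.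

**Step 13**
Reactants: 21 butenolide alkene
Product: 22 [(1R,2S,4aR,5R,8aR)-8a-({[tert-butyl(dimethyl)silyl]oxy}methyl)-1,2-epoxy-5-methyl-1-[2-(2-oxo-2,5-dihydrofuran-3-yl)ethyl]decahydronaphthalen-5-yl]methyl acetate
Conditions: mCPBA, CH2Cl2, 0 °C
Reagents that add atoms: meta-chloroperbenzoic acid, O=C(OO)c1cccc(Cl)c1
Why: Prilezhaev epoxidation takes the electron-rich trisubstituted C8=C9 alkene and not the electron-poor butenolide alkene, from the face anti to the axial C10 substituent.

**Step 14**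
Reactants: 22 epoxide
Product: 24 [(1S,4aR,5R,8aS)-8a-({[tert-butyl(dimethyl)silyl]oxy}methyl)-5-methyl-2-oxo-1-[2-(2-oxo-2,5-dihydrofuran-3-yl)ethyl]decahydronaphthalen-5-yl]methyl acetate, via 9-epi ketone 23 (not isolated)
Conditions: BF3·OEt2 (20 mol %), CH2Cl2, −78 °C; then DBU (20 mol %), rt
Reagents that add atoms: none
Why: Meinwald rearrangement: the Lewis acid opens the epoxide at tertiary C9 and a 1,2-hydride shift from C8 gives the C8 ketone with the side chain axial; catalytic DBU then equilibrates C9 through the enolate to the equatorial side chain, so C9 is set under thermodynamic control.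

**Step 15**
Reactants: 24 C8 ketone
Product: 25 [(1R,4aR,5R,8aR)-8a-({[tert-butyl(dimethyl)silyl]oxy}methyl)-5-methyl-2-methylidene-1-[2-(2-oxo-2,5-dihydrofuran-3-yl)ethyl]decahydronaphthalen-5-yl]methyl acetate
Conditions: Zn, CH2Br2, TiCl4, THF/CH2Cl2, 0 °C → rt
Reagents that add atoms: dibromomethane, BrCBr
Why: Takai–Lombardo methylenation is non-basic and selective for ketones over esters and lactones, so the exocyclic methylene should be installed without loss of the C9 configuration.

**Step 16**
Reactants: 25 silyl ether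
Product: 26 [(1R,4aR,5R,8aR)-8a-(hydroxymethyl)-5-methyl-2-methylidene-1-[2-(2-oxo-2,5-dihydrofuran-3-yl)ethyl]decahydronaphthalen-5-yl]methyl acetate
Conditions: HF·pyridine, THF, 0 °C → rt
Reagents that add atoms: none
Why: Fluoride cleaves the silyl ether (desilylation) under mildly acidic conditions that should not move the acetate.

**Step 17**
Reactants: 26 C20 alcohol
Product: 27 [(1R,4aR,5R,8aR)-8a-formyl-5-methyl-2-methylidene-1-[2-(2-oxo-2,5-dihydrofuran-3-yl)ethyl]decahydronaphthalen-5-yl]methyl acetate (CNP0109410.1)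
Conditions: Dess–Martin periodinane, CH2Cl2, 0 °C → rt
Reagents that add atoms: none
Why: Dess–Martin oxidation of the neopentyl primary alcohol should give the non-enolisable C20 aldehyde without touching the alkenes or esters.

**Compound list**
1 | methyl 2-oxocyclohexane-1-carboxylate | COC(=O)C1CCCCC1=O | starting material
2 | methyl 2-oxo-1-(phenylselanyl)cyclohexane-1-carboxylate | COC(=O)C1([Se]c2ccccc2)CCCCC1=O | intermediate
3 | methyl 2-oxo-1-(phenylseleninyl)cyclohexane-1-carboxylate | COC(=O)C1([Se](=O)c2ccccc2)CCCCC1=O | intermediate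
4 | methyl 6-oxocyclohex-1-ene-1-carboxylate | COC(=O)C1=CCCCC1=O | intermediate
5 | ethyl 2-cyanopropanoate (racemic) | CCOC(=O)C(C)C#N | starting material
6 | methyl (6S)-6-(2-cyano-1-ethoxy-1-oxopropan-2-yl)-2-oxocyclohexane-1-carboxylate (epimers at C1 and at the side-chain carbon) | O=C1CCC[C@@H](C1C(=O)OC)C(C)(C#N)C(=O)OCC | intermediate
7 | methyl (6R)-6-(2-cyano-1-ethoxy-1-oxopropan-2-yl)-2-{[(trifluoromethyl)sulfonyl]oxy}cyclohex-1-ene-1-carboxylate | O=S(=O)(OC1=C(C(=O)OC)[C@H](CCC1)C(C)(C#N)C(=O)OCC)C(F)(F)F | intermediate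
8 | methyl (6S)-6-(2-cyano-1-ethoxy-1-oxopropan-2-yl)-2-ethenylcyclohex-1-ene-1-carboxylate | C=CC1=C(C(=O)OC)[C@H](CCC1)C(C)(C#N)C(=O)OCC | intermediate
9 | methyl (6R)-6-[(1RS)-1-cyanoethyl]-2-ethenylcyclohex-1-ene-1-carboxylate | C=CC1=C(C(=O)OC)[C@H](CCC1)C(C)C#N | intermediate
10 | 1-chloro-3-iodopropane | ClCCCI | starting material
11 | methyl (1S,6R)-1-(3-chloropropyl)-6-[(1RS)-1-cyanoethyl]-2-ethenylcyclohex-2-ene-1-carboxylate | ClCCC[C@@]1(C(=O)OC)C(C=C)=CCC[C@@H]1C(C)C#N | intermediate
12 | methyl (4aR,5R,8aS)-5-cyano-1-ethenyl-5-methyl-4,4a,5,6,7,8-hexahydronaphthalene-8a(3H)-carboxylate | C=CC1=CCC[C@@H]2[C@](C)(C#N)CCC[C@@]12C(=O)OC | intermediate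
13 | (4aR,5R,8aS)-1-ethenyl-8a-(hydroxymethyl)-5-methyl-3,4,4a,5,6,7,8,8a-octahydronaphthalene-5-carbonitrile | C=CC1=CCC[C@@H]2[C@](C)(C#N)CCC[C@@]12CO | intermediate
14 | (4aR,5R,8aS)-8a-({[tert-butyl(dimethyl)silyl]oxy}methyl)-1-ethenyl-5-methyl-3,4,4a,5,6,7,8,8a-octahydronaphthalene-5-carbonitrile | C=CC1=CCC[C@@H]2[C@](C)(C#N)CCC[C@@]12CO[Si](C)(C)C(C)(C)C | intermediate
15 | 1-[(4aR,5R,8aS)-8a-({[tert-butyl(dimethyl)silyl]oxy}methyl)-1-ethenyl-5-methyl-3,4,4a,5,6,7,8,8a-octahydronaphthalen-5-yl]methanimine | C=CC1=CCC[C@@H]2[C@](C)(C=N)CCC[C@@]12CO[Si](C)(C)C(C)(C)C | intermediate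
16 | (4aS,5R,8aS)-8a-({[tert-butyl(dimethyl)silyl]oxy}methyl)-1-ethenyl-5-methyl-3,4,4a,5,6,7,8,8a-octahydronaphthalene-5-carbaldehyde | C=CC1=CCC[C@@H]2[C@](C)(C=O)CCC[C@@]12CO[Si](C)(C)C(C)(C)C | intermediate
17 | [(4aR,5R,8aS)-8a-({[tert-butyl(dimethyl)silyl]oxy}methyl)-1-ethenyl-5-methyl-3,4,4a,5,6,7,8,8a-octahydronaphthalen-5-yl]methanol | C=CC1=CCC[C@@H]2[C@](C)(CO)CCC[C@@]12CO[Si](C)(C)C(C)(C)C | intermediate
18 | [(4aR,5R,8aS)-8a-({[tert-butyl(dimethyl)silyl]oxy}methyl)-1-ethenyl-5-methyl-3,4,4a,5,6,7,8,8a-octahydronaphthalen-5-yl]methyl acetate | C=CC1=CCC[C@@H]2[C@](C)(COC(C)=O)CCC[C@@]12CO[Si](C)(C)C(C)(C)C | intermediate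
19 | 3-bromofuran-2(5H)-one | O=C1OCC=C1Br | starting material
20 | [(4aR,5R,8aS)-1-[2-(9-borabicyclo[3.3.1]nonan-9-yl)ethyl]-8a-({[tert-butyl(dimethyl)silyl]oxy}methyl)-5-methyl-3,4,4a,5,6,7,8,8a-octahydronaphthalen-5-yl]methyl acetate | B1(CCC3=CCC[C@@H]4[C@](C)(COC(C)=O)CCC[C@@]34CO[Si](C)(C)C(C)(C)C)C2CCCC1CCC2 | intermediate
21 | [(4aR,5R,8aS)-8a-({[tert-butyl(dimethyl)silyl]oxy}methyl)-5-methyl-1-[2-(2-oxo-2,5-dihydrofuran-3-yl)ethyl]-3,4,4a,5,6,7,8,8a-octahydronaphthalen-5-yl]methyl acetate | O=C1OCC=C1CCC1=CCC[C@@H]2[C@](C)(COC(C)=O)CCC[C@@]12CO[Si](C)(C)C(C)(C)C | intermediate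
22 | [(1R,2S,4aR,5R,8aR)-8a-({[tert-butyl(dimethyl)silyl]oxy}methyl)-1,2-epoxy-5-methyl-1-[2-(2-oxo-2,5-dihydrofuran-3-yl)ethyl]decahydronaphthalen-5-yl]methyl acetate | O1[C@H]2CC[C@@H]3[C@](C)(COC(C)=O)CCC[C@@]3(CO[Si](C)(C)C(C)(C)C)[C@@]12CCC4=CCOC4=O | intermediate
23 | [(1R,4aR,5R,8aS)-8a-({[tert-butyl(dimethyl)silyl]oxy}methyl)-5-methyl-2-oxo-1-[2-(2-oxo-2,5-dihydrofuran-3-yl)ethyl]decahydronaphthalen-5-yl]methyl acetate | O=C1CC[C@@H]2[C@](C)(COC(C)=O)CCC[C@@]2(CO[Si](C)(C)C(C)(C)C)[C@H]1CCC1=CCOC1=O | intermediate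
24 | [(1S,4aR,5R,8aS)-8a-({[tert-butyl(dimethyl)silyl]oxy}methyl)-5-methyl-2-oxo-1-[2-(2-oxo-2,5-dihydrofuran-3-yl)ethyl]decahydronaphthalen-5-yl]methyl acetate | O=C1CC[C@@H]2[C@](C)(COC(C)=O)CCC[C@@]2(CO[Si](C)(C)C(C)(C)C)[C@@H]1CCC1=CCOC1=O | intermediate
25 | [(1R,4aR,5R,8aR)-8a-({[tert-butyl(dimethyl)silyl]oxy}methyl)-5-methyl-2-methylidene-1-[2-(2-oxo-2,5-dihydrofuran-3-yl)ethyl]decahydronaphthalen-5-yl]methyl acetate | C=C1CC[C@@H]2[C@](C)(COC(C)=O)CCC[C@@]2(CO[Si](C)(C)C(C)(C)C)[C@@H]1CCC1=CCOC1=O | intermediate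
26 | [(1R,4aR,5R,8aR)-8a-(hydroxymethyl)-5-methyl-2-methylidene-1-[2-(2-oxo-2,5-dihydrofuran-3-yl)ethyl]decahydronaphthalen-5-yl]methyl acetate | C=C1CC[C@@H]2[C@](C)(COC(C)=O)CCC[C@@]2(CO)[C@@H]1CCC1=CCOC1=O | intermediate
27 | [(1R,4aR,5R,8aR)-8a-formyl-5-methyl-2-methylidene-1-[2-(2-oxo-2,5-dihydrofuran-3-yl)ethyl]decahydronaphthalen-5-yl]methyl acetate (CNP0109410.1) | C=C1CC[C@@H]2[C@](C)(COC(C)=O)CCC[C@@]2(C=O)[C@@H]1CCC1=CCOC1=O | target

Total step count: 17. Longest linear sequence: 17 steps (1 to 27).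

**Steps most likely to fail**

Step 2. What may go wrong: poor enantiofacial selectivity at the ring β-carbon, or its erosion by reversible (retro-Michael) addition of the stabilised cyano ester anion. The fallback sets out from 4 and comes back at 9, and uses a Mukaiyama–Michael addition, which is not reversible. The trimethylsilyl ketene acetal of S-tert-butyl propanethioate F1 (from the thioester, LiN(iPr)2 and Me3SiCl) is added to 4 under Cu(OTf)2/tert-butyl-bis(oxazoline) catalysis and should give the keto ester thioester F2. Triflation and vinylation as in steps 3 and 4 should give the enol triflate F3 and the diene thioester F4. Ammonolysis of the thioester (NH3, AgOCOCF3, THF) should give the primary amide F5, and dehydration (trifluoroacetic anhydride, pyridine) returns to the route at 9.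

Step 6. What may go wrong: poor facial selectivity in the ring closure at C4 (the cyano group not taking the axial site), or alkylation of the nitrile carbanion before the dienolate, which would fix C4 in an open-chain step. The fallback sets out from 4 and comes back at 12; the methyl group is left out and added last. Michael addition of ethyl cyanoacetate to 4 as in step 2 should give the cyanoacetate adduct F6. Steps 3 to 5 applied to it should give the enol triflate F7, the diene F8 and the cyanomethyl diene ester F9. The annulation of step 6 should then give the C4–H nitrile F10, whose C4 configuration does not matter. LiN(iPr)2 (THF, −78 °C) and MeI then methylate the ring nitrile carbanion from the equatorial direction, away from the axial C10 ester, as is usual for cyclohexanecarbonitrile anions, and return to the route at 12.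

Step 14. What may go wrong: ring contraction by migration of the C7–C8 bond, or migration of a C10 substituent to the C9 cation, in place of the hydride shift. The fallback sets out from 21 and comes back at 24. Dihydroxylation of the C8=C9 alkene (OsO4 cat., N-methylmorpholine N-oxide) anti to the C10 substituent should give the 8,9-diol F11. Dess–Martin oxidation of the secondary hydroxyl should give the α-hydroxy ketone F12. SmI2 (THF/MeOH, −78 °C) should cleave the C9–O bond next to the ketone, and equilibration of C9 with DBU returns to the route at 24.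

**Further compounds**
F1 | step 2 | tert-butyl 1-(trimethylsilyloxy)prop-1-en-1-yl sulfide | CC=C(O[Si](C)(C)C)SC(C)(C)C
F2 | step 2 | methyl (6S)-6-[1-(tert-butylsulfanyl)-1-oxopropan-2-yl]-2-oxocyclohexane-1-carboxylate | O=C1CCC[C@@H](C1C(=O)OC)C(C)C(=O)SC(C)(C)C
F3 | step 2 | methyl (6R)-6-[1-(tert-butylsulfanyl)-1-oxopropan-2-yl]-2-{[(trifluoromethyl)sulfonyl]oxy}cyclohex-1-ene-1-carboxylate | O=S(=O)(OC1=C(C(=O)OC)[C@H](CCC1)C(C)C(=O)SC(C)(C)C)C(F)(F)F
F4 | step 2 | methyl (6R)-6-[1-(tert-butylsulfanyl)-1-oxopropan-2-yl]-2-ethenylcyclohex-1-ene-1-carboxylate | C=CC1=C(C(=O)OC)[C@H](CCC1)C(C)C(=O)SC(C)(C)C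
F5 | step 2 | methyl (6R)-6-(1-amino-1-oxopropan-2-yl)-2-ethenylcyclohex-1-ene-1-carboxylate | C=CC1=C(C(=O)OC)[C@H](CCC1)C(C)C(N)=O
F6 | step 6 | methyl (6R)-6-(1-cyano-2-ethoxy-2-oxoethyl)-2-oxocyclohexane-1-carboxylate | O=C1CCC[C@@H](C1C(=O)OC)C(C#N)C(=O)OCC
F7 | step 6 | methyl (6R)-6-(1-cyano-2-ethoxy-2-oxoethyl)-2-{[(trifluoromethyl)sulfonyl]oxy}cyclohex-1-ene-1-carboxylate | O=S(=O)(OC1=C(C(=O)OC)[C@H](CCC1)C(C#N)C(=O)OCC)C(F)(F)F
F8 | step 6 | methyl (6R)-6-(1-cyano-2-ethoxy-2-oxoethyl)-2-ethenylcyclohex-1-ene-1-carboxylate | C=CC1=C(C(=O)OC)[C@H](CCC1)C(C#N)C(=O)OCC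
F9 | step 6 | methyl (6R)-6-(cyanomethyl)-2-ethenylcyclohex-1-ene-1-carboxylate | C=CC1=C(C(=O)OC)[C@H](CCC1)CC#N
F10 | step 6 | methyl (4aR,8aS)-5-cyano-1-ethenyl-4,4a,5,6,7,8-hexahydronaphthalene-8a(3H)-carboxylate (either configuration at C5) | C=CC1=CCC[C@@H]2C(C#N)CCC[C@@]12C(=O)OC
F11 | step 14 | [(1R,2S,4aR,5R,8aR)-8a-({[tert-butyl(dimethyl)silyl]oxy}methyl)-1,2-dihydroxy-5-methyl-1-[2-(2-oxo-2,5-dihydrofuran-3-yl)ethyl]decahydronaphthalen-5-yl]methyl acetate | O[C@H]1CC[C@@H]2[C@](C)(COC(C)=O)CCC[C@@]2(CO[Si](C)(C)C(C)(C)C)[C@]1(O)CCC1=CCOC1=O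
F12 | step 14 | [(1R,4aR,5R,8aR)-8a-({[tert-butyl(dimethyl)silyl]oxy}methyl)-1-hydroxy-5-methyl-2-oxo-1-[2-(2-oxo-2,5-dihydrofuran-3-yl)ethyl]decahydronaphthalen-5-yl]methyl acetate | O=C1CC[C@@H]2[C@](C)(COC(C)=O)CCC[C@@]2(CO[Si](C)(C)C(C)(C)C)[C@]1(O)CCC1=CCOC1=O
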